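The route rests on cutting ring A'' of the 4-methoxyphenyl flavone unit at C8''–C7''. This ring is a phloroglucinol whose C8'' carries C3' of ring B between the oxygenated carbons C7'' and C8a'', which makes it an isomer of a 6-(arylmethyl)-4-methoxy-2-pyrone. Hot Mg(OMe)2 opens such a pyrone and recloses it on the benzylic carbon. One operation therefore delivers the carbocycle, the hindered biaryl junction already in place, and a single methyl ether at O5'' that forces later chromone closure toward the 8''-linked isomer. The precursor is 4-methoxy-2-pyrone bearing a 2-benzyloxy-5-bromobenzyl group at C6; the bromine is the handle for the second flavone.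

Key step: step 7

Locants: unit 1 is the 5,7-dihydroxyflavone half (rings A, C and B; plain and single-primed locants). Unit 2 is the other half (rings A'', C'' and the 4-methoxyphenyl ring; double- and triple-primed locants).
Remark on the chemistry: the C3'–C8'' biaryl axis is taken as configurationally labile at room temperature, in line with the target SMILES, so no stereochemical element has to be set.

Step 1
Reactants: 1 2-hydroxyphenylacetic acid
Product: 2 2-(5-bromo-2-hydroxyphenyl)acetic acid
Conditions: NBS (1.0 equiv), MeCN, 0 °C → rt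
Reagents that add atoms: N-bromosuccinimide, O=C1CCC(=O)N1Br
Why: Electrophilic aromatic bromination in which the phenol is the dominant director and sends bromine to the open position para to it, the carbon that later becomes C1' of ring B.

Step 2
Reactants: 2 2-(5-bromo-2-hydroxyphenyl)acetic acid
Product: 3 benzyl 2-[2-(benzyloxy)-5-bromophenyl]acetate
Conditions: BnBr (2.2 equiv), K2CO3, DMF, 50 °C
Reagents that add atoms: benzyl bromide, BrCc1ccccc1
Why: Williamson etherification of the phenoxide and SN2 alkylation of the carboxylate run in the same pot and mask the phenol, which would otherwise lactonise onto the side chain or quench the later carbanions.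

Step 3
Reactants: 3 benzyl 2-[2-(benzyloxy)-5-bromophenyl]acetate
Product: 4 2-[2-(benzyloxy)-5-bromophenyl]-N-methoxy-N-methylacetamide
Conditions: MeNH(OMe)·HCl, i-PrMgCl, THF, −20 → 0 °C; 1 M HCl
Reagents that add atoms: N,O-dimethylhydroxylamine hydrochloride, CNOC.Cl
Why: Weinreb amide synthesis by aminolysis of the ester with the chloromagnesium amide formed in situ, the Grignard reagent being consumed by the amine salt faster than it can exchange with the electron-rich aryl bromide at this temperature.

Step 4
Reactants: 4 2-[2-(benzyloxy)-5-bromophenyl]-N-methoxy-N-methylacetamide; 5 methyl acetoacetate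
Product: 7 methyl 6-[2-(benzyloxy)-5-bromophenyl]-3,5-dioxohexanoate, via methyl acetoacetate dianion 6 (not isolated)
Conditions: 5 (2 equiv), NaH then n-BuLi, THF, 0 °C; add 4, −78 → 0 °C; 1 M HCl
Reagents that add atoms: none
Why: Crossed Claisen-type γ-acylation of the acetoacetate dianion, in which the terminal carbanion adds to the Weinreb amide, whose chelated tetrahedral adduct blocks over-addition and whose α-protons are far less acidic than those of an arylacetyl ester, chloride or imidazolide, so that proton transfer is held back.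

Step 5
Reactants: 7 methyl 6-[2-(benzyloxy)-5-bromophenyl]-3,5-dioxohexanoate
Product: 8 6-[2-(benzyloxy)-5-bromobenzyl]-4-hydroxy-2H-pyran-2-one
Conditions: DBU, toluene, reflux; 1 M HCl
Reagents that add atoms: none
Why: Base-induced lactonisation of a 3,5-dioxo ester, in which the C5 enolate oxygen displaces methoxide from the ester (6-exo-trig) and the acidic hydroxypyrone is held as its amidinium salt, while DBU is too weak to deprotonate the benzylic carbon of the already anionic tricarbonyl, so closure on carbon does not compete here.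

Step 6
Reactants: 8 6-[2-(benzyloxy)-5-bromobenzyl]-4-hydroxy-2H-pyran-2-one
Product: 9 6-[2-(benzyloxy)-5-bromobenzyl]-4-methoxy-2H-pyran-2-one
Conditions: Me2SO4, K2CO3, acetone, reflux
Reagents that add atoms: dimethyl sulfate, COS(=O)(=O)OC
Why: O-alkylation of the vinylogous acid with a hard methylating agent under K2CO3 is the standard entry to 4-methoxy-2-pyrones and favours the 4-oxygen over C3 and over the lactone carbonyl oxygen.

Step 7
Reactants: 9 6-[2-(benzyloxy)-5-bromobenzyl]-4-methoxy-2H-pyran-2-one
Product: 11 2-[2-(benzyloxy)-5-bromophenyl]-5-methoxybenzene-1,3-diol, via ring-opened keto enoate 10 (not isolated)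
Conditions: Mg(OMe)2 (3 equiv), MeOH, Ar, reflux → 100 °C (sealed vessel); 1 M HCl
Reagents that add atoms: none
Why: Methoxide adds to the lactone carbonyl of 9 and releases the ring oxygen as an enolate, giving keto enoate 10 (numbered from the ester carbon C1), in which the former ring double bond still holds C1 and the C4 methylene on the same side (E by the sequence rule). Proton exchange in methanol makes the enolate at benzylic C6 available beside the more stable but unproductive C4 dienolate, because C6 is acidified by the ketone, by ring B and inductively by the meta bromine. C6 attacks C1 in an intramolecular Claisen (Dieckmann-type) condensation, a 6-(enolendo)-exo-trig closure of carbocyclic ring A'' that forms the C8''–C7'' bond, and loss of methoxide followed by enolisation gives the magnesium bis-phenoxide of 11; the closest known reaction type is the alkoxide-induced conversion of 4-methoxy-6-methyl-2-pyrone and of 3,5-dioxohexanoates into phloroglucinol ethers. The selectivity required is closure on carbon instead of return to the pyrone through oxygen, and it is secured because lactone formation is reversible under methoxide whereas aromatisation and phenoxide formation are not, with divalent magnesium binding the developing 1,3-dioxygenated array. The spectators are chosen for this step: methoxide in methanol makes exchange at the enol ether degenerate, the benzyl ether denies the ketone a free ortho phenoxide that would condense to a benzofuran, and the aryl bromide is inert to alkoxide. No stereocentre is created, and the mirror symmetry of 11, with its methyl ether para to ring B, removes any regiochemical choice from the next acylation.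

Step 8
Reactants: 11 2-[2-(benzyloxy)-5-bromophenyl]-5-methoxybenzene-1,3-diol
Product: 12 1-[3-(2-benzyloxy-5-bromophenyl)-2,4-dihydroxy-6-methoxyphenyl]ethanone
Conditions: Ac2O (1.2 equiv), BF3·OEt2, CH2Cl2, 0 → 40 °C; aq. NaOAc/MeOH, 50 °C
Reagents that add atoms: acetic anhydride, CC(=O)OC(C)=O
Why: Friedel–Crafts C-acylation of a phloroglucinol-type ring whose two free positions are equivalent and far more nucleophilic than brominated ring B, where the BF2 chelate of the o-hydroxy ketone stops a second acylation and BF3·OEt2 without a soft nucleophile leaves aryl benzyl ethers intact.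

Step 9
Reactants: 12 1-[3-(2-benzyloxy-5-bromophenyl)-2,4-dihydroxy-6-methoxyphenyl]ethanone
Product: 13 1-[4-(benzyloxy)-3-(2-benzyloxy-5-bromophenyl)-2-hydroxy-6-methoxyphenyl]ethanone
Conditions: BnBr (1.05 equiv), K2CO3, acetone, reflux
Reagents that add atoms: benzyl bromide, BrCc1ccccc1
Why: Williamson etherification that discriminates by hydrogen bonding, since the phenol ortho to the acetyl group is chelated and stays free while one equivalent of BnBr alkylates the para phenol, the future O7''.

Step 10
Reactants: 13 1-[4-(benzyloxy)-3-(2-benzyloxy-5-bromophenyl)-2-hydroxy-6-methoxyphenyl]ethanone; 14 4-methoxybenzoyl chloride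
Product: 16 7-(benzyloxy)-8-[2-(benzyloxy)-5-bromophenyl]-5-methoxy-2-(4-methoxyphenyl)-4H-chromen-4-one, via 1,3-diketone 15 (not isolated)
Conditions: LiN(SiMe3)2 (3.5 equiv), THF, −78 °C; 14, −78 → 0 °C; 1 M HCl; crude 15, p-TsOH·H2O (cat.), toluene, 90 °C
Reagents that add atoms: none
Why: Crossed Claisen acylation of the lithium phenoxide-enolate dianion by the aroyl chloride (any O-aroylated material reaches the same diketone by Baker–Venkataraman acyl shift under the excess base) followed by acid-catalysed cyclodehydration, in which only the phenol next to ring B is free, so ring C'' closes through that oxygen and ring B ends up at C8''.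

Step 11
Reactants: 16 7-(benzyloxy)-8-[2-(benzyloxy)-5-bromophenyl]-5-methoxy-2-(4-methoxyphenyl)-4H-chromen-4-one
Product: 17 2,4,6-trichlorophenyl 4-(benzyloxy)-3-[7-(benzyloxy)-5-methoxy-2-(4-methoxyphenyl)-4-oxo-4H-chromen-8-yl]benzoate
Conditions: Pd(OAc)2 (cat.), Xantphos, Et3N, 2,4,6-trichlorophenyl formate, toluene, 100 °C (sealed tube)
Reagents that add atoms: 2,4,6-trichlorophenyl formate, O=COc1c(Cl)cc(Cl)cc1Cl
Why: Palladium-catalysed aryloxycarbonylation, in which Et3N releases CO and the phenol from the formate, the unhindered aryl bromide adds oxidatively to zerovalent palladium, CO inserts and the phenoxide intercepts the acyl complex, so that an activated ester is obtained directly without CO gas, hydrolysis or acid chloride formation.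

Step 12
Reactants: 18 2,4,6-trihydroxyacetophenone
Product: 19 1-[2,4-bis(benzyloxy)-6-hydroxyphenyl]ethanone
Conditions: BnBr (2.1 equiv), K2CO3, DMF, 60 °C
Reagents that add atoms: benzyl bromide, BrCc1ccccc1
Why: Double Williamson etherification that stops by itself, because once the 4-OH and one ortho OH have reacted the last phenol is chelated to the ketone and remains free.

Step 13
Reactants: 17 2,4,6-trichlorophenyl 4-(benzyloxy)-3-[7-(benzyloxy)-5-methoxy-2-(4-methoxyphenyl)-4-oxo-4H-chromen-8-yl]benzoate; 19 1-[2,4-bis(benzyloxy)-6-hydroxyphenyl]ethanone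
Product: 21 5,7-bis(benzyloxy)-2-{4-(benzyloxy)-3-[7-(benzyloxy)-5-methoxy-2-(4-methoxyphenyl)-4-oxo-4H-chromen-8-yl]phenyl}-4H-chromen-4-one, via 1,3-diketone 20 (not isolated)
Conditions: 19 (2 equiv), LiN(SiMe3)2 (4 equiv), THF, −78 °C; 17, −78 → 0 °C; 1 M HCl; crude 20, p-TsOH·H2O (cat.), toluene, 80 °C
Reagents that add atoms: none
Why: Crossed Claisen condensation of the dianion of the cheap ketone (used in excess so that it also serves as base for the product and no free amide base meets the ester) with the activated aryl ester, again self-correcting through the Baker–Venkataraman shift, then acid-catalysed cyclodehydration through the only free phenol to close ring C, the 2-aryl-substituted chromone of unit 2 being a much poorer acceptor than the trichlorophenyl ester at low temperature.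

Step 14
Reactants: 21 5,7-bis(benzyloxy)-2-{4-(benzyloxy)-3-[7-(benzyloxy)-5-methoxy-2-(4-methoxyphenyl)-4-oxo-4H-chromen-8-yl]phenyl}-4H-chromen-4-one
Product: 22 podocarpusflavone A
Conditions: BCl3 (excess), C6HMe5, CH2Cl2, −78 °C → rt; H2O, 1 M HCl
Reagents that add atoms: none
Why: Lewis acid ether cleavage, in which BCl3 removes the four benzyl groups as cations that pentamethylbenzene traps (preventing C-benzylation of rings A and A'') and cleaves the 5''-methyl ether because boron is chelated between O5'' and the C4'' carbonyl, whereas the unchelated 4'''-methyl ether is not attacked by BCl3 at or below room temperature.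

Compound list
1 | 2-hydroxyphenylacetic acid | OC(=O)Cc1ccccc1O | starting material
2 | 2-(5-bromo-2-hydroxyphenyl)acetic acid | OC(=O)Cc1cc(Br)ccc1O | intermediate
3 | benzyl 2-[2-(benzyloxy)-5-bromophenyl]acetate | O=C(Cc1cc(Br)ccc1OCc1ccccc1)OCc1ccccc1 | intermediate
4 | 2-[2-(benzyloxy)-5-bromophenyl]-N-methoxy-N-methylacetamide | CON(C)C(=O)Cc1cc(Br)ccc1OCc1ccccc1 | intermediate
5 | methyl acetoacetate | COC(=O)CC(C)=O | starting material
6 | sodium lithium dianion of methyl acetoacetate | [Na+].[Li+].COC(=O)[CH-]C(=O)[CH2-] | intermediate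
7 | methyl 6-[2-(benzyloxy)-5-bromophenyl]-3,5-dioxohexanoate | COC(=O)CC(=O)CC(=O)Cc1cc(Br)ccc1OCc1ccccc1 | intermediate
8 | 6-[2-(benzyloxy)-5-bromobenzyl]-4-hydroxy-2H-pyran-2-one | Oc1cc(Cc2cc(Br)ccc2OCc2ccccc2)oc(=O)c1 | intermediate
9 | 6-[2-(benzyloxy)-5-bromobenzyl]-4-methoxy-2H-pyran-2-one | COc1cc(Cc2cc(Br)ccc2OCc2ccccc2)oc(=O)c1 | intermediate
10 | methyl (2E)-6-[2-(benzyloxy)-5-bromophenyl]-3-methoxy-5-oxohex-2-enoate | COC(=O)/C=C(/OC)CC(=O)Cc1cc(Br)ccc1OCc1ccccc1 | intermediate
11 | 2-[2-(benzyloxy)-5-bromophenyl]-5-methoxybenzene-1,3-diol | COc1cc(O)c(c(O)c1)-c1cc(Br)ccc1OCc1ccccc1 | intermediate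
12 | 1-[3-(2-benzyloxy-5-bromophenyl)-2,4-dihydroxy-6-methoxyphenyl]ethanone | CC(=O)c1c(OC)cc(O)c(c1O)-c1cc(Br)ccc1OCc1ccccc1 | intermediate
13 | 1-[4-(benzyloxy)-3-(2-benzyloxy-5-bromophenyl)-2-hydroxy-6-methoxyphenyl]ethanone | CC(=O)c1c(OC)cc(OCc2ccccc2)c(c1O)-c1cc(Br)ccc1OCc1ccccc1 | intermediate
14 | 4-methoxybenzoyl chloride | COc1ccc(cc1)C(Cl)=O | starting material
15 | 1-[4-(benzyloxy)-3-(2-benzyloxy-5-bromophenyl)-2-hydroxy-6-methoxyphenyl]-3-(4-methoxyphenyl)propane-1,3-dione | COc1ccc(cc1)C(=O)CC(=O)c1c(OC)cc(OCc2ccccc2)c(c1O)-c1cc(Br)ccc1OCc1ccccc1 | intermediate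
16 | 7-(benzyloxy)-8-[2-(benzyloxy)-5-bromophenyl]-5-methoxy-2-(4-methoxyphenyl)-4H-chromen-4-one | COc1ccc(cc1)-c1cc(=O)c2c(OC)cc(OCc3ccccc3)c(-c3cc(Br)ccc3OCc3ccccc3)c2o1 | intermediate
17 | 2,4,6-trichlorophenyl 4-(benzyloxy)-3-[7-(benzyloxy)-5-methoxy-2-(4-methoxyphenyl)-4-oxo-4H-chromen-8-yl]benzoate | COc1ccc(cc1)-c1cc(=O)c2c(OC)cc(OCc3ccccc3)c(-c3cc(ccc3OCc3ccccc3)C(=O)Oc3c(Cl)cc(Cl)cc3Cl)c2o1 | intermediate
18 | 2,4,6-trihydroxyacetophenone | CC(=O)c1c(O)cc(O)cc1O | starting material
19 | 1-[2,4-bis(benzyloxy)-6-hydroxyphenyl]ethanone | CC(=O)c1c(O)cc(OCc2ccccc2)cc1OCc1ccccc1 | intermediate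
20 | 1-[2,4-bis(benzyloxy)-6-hydroxyphenyl]-3-{4-(benzyloxy)-3-[7-(benzyloxy)-5-methoxy-2-(4-methoxyphenyl)-4-oxo-4H-chromen-8-yl]phenyl}propane-1,3-dione | COc1ccc(cc1)-c1cc(=O)c2c(OC)cc(OCc3ccccc3)c(-c3cc(ccc3OCc3ccccc3)C(=O)CC(=O)c3c(O)cc(OCc4ccccc4)cc3OCc3ccccc3)c2o1 | intermediate
21 | 5,7-bis(benzyloxy)-2-{4-(benzyloxy)-3-[7-(benzyloxy)-5-methoxy-2-(4-methoxyphenyl)-4-oxo-4H-chromen-8-yl]phenyl}-4H-chromen-4-one | COc1ccc(cc1)-c1cc(=O)c2c(OC)cc(OCc3ccccc3)c(-c3cc(ccc3OCc3ccccc3)-c3cc(=O)c4c(OCc5ccccc5)cc(OCc5ccccc5)cc4o3)c2o1 | intermediate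
22 | podocarpusflavone A, 8-[5-(5,7-dihydroxy-4-oxo-4H-chromen-2-yl)-2-hydroxyphenyl]-5,7-dihydroxy-2-(4-methoxyphenyl)-4H-chromen-4-one | COc1ccc(-c2cc(=O)c3c(O)cc(O)c(-c4cc(-c5cc(=O)c6c(O)cc(O)cc6o5)ccc4O)c3o2)cc1 | target

Total step count: 14. Longest linear sequence: 13 steps (steps 1–11, 13 and 14, from 1 to 22). Step 12 is a one-step side branch.

Steps most likely to fail

1. Step 7.
- What may go wrong: the opened chain may rest as its C4 dienolate without closing on carbon, or it may fragment by retro-Claisen cleavage at the ketone on prolonged heating.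
- Fallback: the biaryl bond is made by cross-coupling instead of ring synthesis. It sets out from 18 and rejoins the route at 13.
- Mono-benzylation of the unchelated 4-OH of 18 (BnBr, 1 equiv, K2CO3, acetone) should give 1-[4-(benzyloxy)-2,6-dihydroxyphenyl]ethanone F1.
- Mono-methylation of one of the two equivalent ortho phenols (Me2SO4, 1 equiv, K2CO3, acetone) should give 1-[4-(benzyloxy)-2-hydroxy-6-methoxyphenyl]ethanone F2.
- Iodination ortho to the free phenol, the usual site in 2-hydroxy-4,6-dialkoxyacetophenones (NIS, catalytic CF3CO2H, MeCN), should give 1-[4-(benzyloxy)-2-hydroxy-3-iodo-6-methoxyphenyl]ethanone F3.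
- Suzuki–Miyaura coupling of F3 with commercial [2-(benzyloxy)-5-bromophenyl]boronic acid (Pd(PPh3)4, aq. Na2CO3, DME, 80 °C), in which the C–I bond reacts ahead of the C–Br bond, leads to 13.

2. Step 4.
- What may go wrong: proton transfer from the benzylic α-position of the amide to the strongly basic dianion may outrun addition and simply return both partners.
- Fallback: the same bond is formed without any base. It sets out from 3 and 5 and rejoins the route at 7.
- Saponification of 3 (LiOH, THF/H2O) gives 2-[2-(benzyloxy)-5-bromophenyl]acetic acid F4, and oxalyl chloride with catalytic DMF gives 2-[2-(benzyloxy)-5-bromophenyl]acetyl chloride F5.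
- Separately, 5 is silylated (Me3SiCl, Et3N) to methyl 3-(trimethylsilyloxy)but-2-enoate F6. A second silylation (LiN(i-Pr)2, Me3SiCl, THF, −78 °C) gives 1-methoxy-1,3-bis(trimethylsilyloxy)buta-1,3-diene F7.
- F5 acylates the terminal carbon of F7 in CH2Cl2 (−78 → 20 °C), and dilute acid removes the remaining silyl group to give 7.

3. Step 14.
- What may go wrong: the 5''-methyl ether may be cleaved incompletely at temperatures where the 4'''-methyl ether is safe. The 4'''-ether may erode if the reaction is forced, or benzyl groups may transfer to ring carbons.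
- Fallback: the two kinds of ether are removed in separate operations by different mechanisms. It sets out from 21 and ends at 22.
- Hydrogenolysis (H2, Pd/C, THF/MeOH) removes the four benzyl groups under neutral conditions and should give 5''-O-methylpodocarpusflavone A F8.
- AlCl3 in MeCN at reflux then cleaves only the methyl ether held in the chelate with the C4'' carbonyl, giving 22.

Further compounds
F1 | step 7 | 1-[4-(benzyloxy)-2,6-dihydroxyphenyl]ethanone | CC(=O)c1c(O)cc(OCc2ccccc2)cc1O
F2 | step 7 | 1-[4-(benzyloxy)-2-hydroxy-6-methoxyphenyl]ethanone | CC(=O)c1c(O)cc(OCc2ccccc2)cc1OC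
F3 | step 7 | 1-[4-(benzyloxy)-2-hydroxy-3-iodo-6-methoxyphenyl]ethanone | CC(=O)c1c(OC)cc(OCc2ccccc2)c(I)c1O
F4 | step 4 | 2-[2-(benzyloxy)-5-bromophenyl]acetic acid | OC(=O)Cc1cc(Br)ccc1OCc1ccccc1
F5 | step 4 | 2-[2-(benzyloxy)-5-bromophenyl]acetyl chloride | ClC(=O)Cc1cc(Br)ccc1OCc1ccccc1
F6 | step 4 | methyl 3-(trimethylsilyloxy)but-2-enoate (double-bond isomers) | COC(=O)C=C(C)O[Si](C)(C)C
F7 | step 4 | 1-methoxy-1,3-bis(trimethylsilyloxy)buta-1,3-diene | COC(=CC(=C)O[Si](C)(C)C)O[Si](C)(C)C
F8 | step 14 | 5''-O-methylpodocarpusflavone A, 8-[5-(5,7-dihydroxy-4-oxo-4H-chromen-2-yl)-2-hydroxyphenyl]-7-hydroxy-5-methoxy-2-(4-methoxyphenyl)-4H-chromen-4-one | COc1ccc(cc1)-c1cc(=O)c2c(OC)cc(O)c(-c3cc(ccc3O)-c3cc(=O)c4c(O)cc(O)cc4o3)c2o1
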